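**Retrosynthetic overview**

1. Numbering used below (bisabolane positions): ring C1 (bears C7), C2 (OAng), C3 (OH), C4 (Me = C15)–C5 oxirane, C6 (CH2); side chain C7(=C14H2)–C8(OAng)–C9–C10/C11 oxirane. End game: Shi epoxidation of C10=C11, C3–OH-directed epoxidation of C4=C5 and double angeloylation lead back to triene diol 22.
2. 22 comes by cross-metathesis, Brown allylation and i-Bu2AlH reduction from the cis-fused α-methylene-γ-butyrolactone 19, whose lactone carbonyl is C8 and whose ring oxygen is the C2 oxygen (temporary ring, C8 at the acid level).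
3. Key disconnection C1–C6: 19 from bromide 18 by a 6-exo radical allylation (addition–fragmentation). Enabling feature: in the target the C2–O bond and the C1–C7 bond are cis on the cyclohexane, so O–C2–C1–C7–C8 can be tied into a five-membered lactone. As a butenolide this ring makes C1 an electrophilic β-carbon and lets the C3 tether deliver C6 only to the face that gives the cis fusion (the correct C1). The PhS group on C14 leaves to give the C7=C14 methylene.
4. 18 comes from allylic alcohol 12 (acylation, ring-closing metathesis to the butenolide); 12 from (R)-glyceraldehyde acetonide 5 (C1, C2, C3) and the (Z)-alkenyllithium of 4 (C4, C5, C6, C15) by Felkin–Anh addition.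
5. Order of ring formation: butenolide (step 10), cyclohexene (step 13), lactone opened again (steps 14 and 15), C4–C5 oxirane (step 19), C10–C11 oxirane (step 20).

Key step: step 13

Remark: lactol 20 is carried as a mixture of anomers, because it reacts through its open hydroxy-aldehyde form.

**Route**

Step 1
Reactants: 1 but-2-yn-1-ol
Product: 3 (Z)-3-iodobut-2-en-1-ol, via cyclic alkenylalanate 2 (not isolated)
Conditions: NaAlH2(OCH2CH2OMe)2, THF, 0 °C to rt; then I2, −78 °C to 0 °C
Reagents that add atoms: iodine, II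
Why: Hydroxyl-directed trans-hydroalumination of the propargylic alcohol places aluminium on the methyl-bearing carbon in a five-membered alanate, and iodinolysis with retention gives the (Z)-vinyl iodide whose geometry later becomes the cis C4=C5 ring alkene.

Step 2
Reactants: 3 (Z)-3-iodobut-2-en-1-ol
Product: 4 tert-butyl{[(2Z)-3-iodobut-2-en-1-yl]oxy}diphenylsilane
Conditions: TBDPSCl, imidazole, DMF, rt
Reagents that add atoms: tert-butyl(chloro)diphenylsilane, CC(C)(C)[Si](Cl)(c1ccccc1)c1ccccc1
Why: Imidazole-promoted silylation (silyl ether protection) of the primary allylic alcohol gives a group that should survive t-BuLi and the later acidic and basic steps.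

Step 3
Reactants: 4 tert-butyl{[(2Z)-3-iodobut-2-en-1-yl]oxy}diphenylsilane, 5 (R)-2,2-dimethyl-1,3-dioxolane-4-carbaldehyde
Product: 7 (1S,2Z)-4-[(tert-butyldiphenylsilyl)oxy]-1-[(4R)-2,2-dimethyl-1,3-dioxolan-4-yl]-2-methylbut-2-en-1-ol (anti adduct), via (Z)-alkenyllithium 6 (not isolated)
Conditions: t-BuLi (2.1 equiv), Et2O, −78 °C; then 5, −78 °C; aq. NH4Cl
Reagents that add atoms: none
Why: Iodine–lithium exchange keeps the (Z)-geometry, and addition of the alkenyllithium to the α-alkoxy aldehyde under Felkin–Anh (non-chelation) control should favour the anti (erythro) alcohol, which sets C3 relative to the chiral-pool centre C2.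

Step 4
Reactants: 7 anti alcohol
Product: 8 PMB ether of 7 (C3–OPMB)
Conditions: NaH, PMBCl, Bu4NI (cat.), THF/DMF, 0 °C to rt
Reagents that add atoms: 4-methoxybenzyl chloride, COc1ccc(CCl)cc1
Why: Williamson etherification; PMB is chosen because it does not migrate to a neighbouring alkoxide and is removed late under neutral oxidative conditions.

Step 5
Reactants: 8 PMB ether
Product: 9 (2R,3S,4Z)-6-[(tert-butyldiphenylsilyl)oxy]-3-[(4-methoxybenzyl)oxy]-4-methylhex-4-ene-1,2-diol
Conditions: AcOH/H2O (4:1), 40 °C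
Reagents that add atoms: none
Why: Acid-catalysed hydrolysis of the terminal isopropylidene acetal, to which the PMB and TBDPS ethers should be stable.

Step 6
Reactants: 9 diol
Product: 11 (2R)-2-{(1S,2Z)-4-[(tert-butyldiphenylsilyl)oxy]-1-[(4-methoxybenzyl)oxy]-2-methylbut-2-en-1-yl}oxirane, via primary monotosylate 10 (not isolated)
Conditions: TsCl, Et3N, Bu2SnO (cat.), CH2Cl2, 0 °C; then K2CO3, MeOH, 0 °C to rt
Reagents that add atoms: none
Why: Tin-catalysed regioselective sulfonylation of the primary hydroxyl followed by base-induced 3-exo-tet closure (intramolecular Williamson reaction) gives the terminal epoxide without touching C2.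

Step 7
Reactants: 11 epoxide
Product: 12 (3R,4S,5Z)-7-[(tert-butyldiphenylsilyl)oxy]-4-[(4-methoxybenzyl)oxy]-5-methylhepta-1,5-dien-3-ol
Conditions: Me3S+ I− (4 equiv), n-BuLi, THF, −10 °C to rt
Reagents that add atoms: trimethylsulfonium iodide, C[S+](C)C.[I-]
Why: Dimethylsulfonium methylide opens the epoxide at CH2 and the sulfonium intermediate eliminates dimethyl sulfide (one-carbon homologation of a terminal epoxide to an allylic alcohol), so that C2 keeps its configuration and C1 becomes a vinyl carbon.

Step 8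
Reactants: 13 2-(bromomethyl)acrylic acid
Product: 14 2-[(phenylsulfanyl)methyl]acrylic acid
Conditions: PhSH, Et3N (2 equiv), CH2Cl2, 0 °C to rt; then aq. HCl
Reagents that add atoms: thiophenol, Sc1ccccc1
Why: Thiolate substitution on the 2-(bromomethyl)acrylate (SN2 and SN2′ give the same product) installs the phenylsulfanyl group that later leaves as a radical.

Step 9
Reactants: 12 allylic alcohol, 14 2-[(phenylsulfanyl)methyl]acrylic acid
Product: 15 (3R,4S,5Z)-7-[(tert-butyldiphenylsilyl)oxy]-4-[(4-methoxybenzyl)oxy]-5-methylhepta-1,5-dien-3-yl 2-[(phenylsulfanyl)methyl]acrylate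
Conditions: DCC, DMAP (cat.), CH2Cl2, 0 °C to rt
Reagents that add atoms: none
Why: Steglich esterification of the secondary allylic alcohol brings the C7/C8/C14 unit onto the C2 oxygen.

Step 10
Reactants: 15 acrylate ester
Product: 16 (5R)-5-{(1S,2Z)-4-[(tert-butyldiphenylsilyl)oxy]-1-[(4-methoxybenzyl)oxy]-2-methylbut-2-en-1-yl}-3-[(phenylsulfanyl)methyl]furan-2(5H)-one
Conditions: (H2IMes)(PCy3)Cl2Ru=CHPh (second-generation Grubbs catalyst, 5 mol%), PhMe (5 mM), 80 °C
Reagents that add atoms: none
Why: Ring-closing metathesis between the vinyl group and the 1,1-disubstituted acrylate should close the five-membered butenolide (C1=C7), while the trisubstituted (Z)-alkene is too hindered to take part.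

Step 11
Reactants: 16 silyl ether
Product: 17 (5R)-5-{(1S,2Z)-4-hydroxy-1-[(4-methoxybenzyl)oxy]-2-methylbut-2-en-1-yl}-3-[(phenylsulfanyl)methyl]furan-2(5H)-one
Conditions: HF·pyridine, THF/pyridine, 0 °C to rt
Reagents that add atoms: none
Why: Fluoride-mediated desilylation under weakly acidic conditions frees the primary allylic alcohol without epimerising the base-sensitive butenolide γ-carbon (C2).

Step 12
Reactants: 17 allylic alcohol
Product: 18 (5R)-5-{(1S,2Z)-4-bromo-1-[(4-methoxybenzyl)oxy]-2-methylbut-2-en-1-yl}-3-[(phenylsulfanyl)methyl]furan-2(5H)-one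
Conditions: CBr4, PPh3, 2,6-lutidine, CH2Cl2, −20 °C
Reagents that add atoms: carbon tetrabromide, BrC(Br)(Br)Br
Why: Appel bromination of the primary allylic alcohol under neutral conditions should keep the (Z)-alkene and the butenolide intact.

Step 13
Reactants: 18 allylic bromide
Product: 19 (3aS,7S,7aR)-7-[(4-methoxybenzyl)oxy]-6-methyl-3-methylidene-3a,4,7,7a-tetrahydro-1-benzofuran-2(3H)-one
Conditions: Bu3SnSnBu3 (1.5 equiv), hν (sunlamp), PhH (5 mM), 30–40 °C
Reagents that add atoms: none
Why: Photolysis of the ditin gives Bu3Sn radicals that abstract bromine from the allylic bromide; the allylic radical adds through its CH2 terminus (C6) to the butenolide β-carbon (C1), and the α-lactonyl radical at C7 expels a PhS radical by β-scission, which forms the C7=C14 methylene and is converted by the ditin into Bu3SnSPh and a new Bu3Sn radical (chain). The closest known reaction type is the radical allylation with allyl sulfides and ditin (addition–fragmentation, SH2′ allyl transfer), here run intramolecularly as a cyclisation onto an unsaturated lactone. The cyclohexene ring is closed in the 6-exo-trig mode onto the endocyclic butenolide alkene. The new stereocentre C1 is controlled by C2 through the tether: the chain on the butenolide γ-carbon can reach the β-carbon only on its own face, so the bicycle must be cis-fused, which is the cis C1/C2 relationship of the target. The step needs attack through C6 and not C4 of the ambident allylic radical, bromine abstraction in preference to C–S cleavage, and no premature reduction of the slowly adding stabilised radical; these should be secured by ring size (attack through C4 would give a cyclobutane), by the much faster halogen abstraction, and by the absence of any hydrogen donor, while only the (Z)-configured radical can cyclise at all.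

Step 14
Reactants: 19 α-methylene lactone
Product: 20 (3aS,7S,7aR)-7-[(4-methoxybenzyl)oxy]-6-methyl-3-methylidene-2,3,3a,4,7,7a-hexahydro-1-benzofuran-2-ol (lactol; anomer mixture)
Conditions: i-Bu2AlH (1.1 equiv), CH2Cl2, −78 °C; then aq. KNaC4H4O6
Reagents that add atoms: none
Why: Low-temperature 1,2-reduction of the γ-lactone by the aluminium hydride should stop at the lactol, a masked 2-substituted acrolein at C8.

Step 15
Reactants: 20 lactol
Product: 21 (1R,2S,6S)-6-[(3S)-3-hydroxyhexa-1,5-dien-2-yl]-2-[(4-methoxybenzyl)oxy]-3-methylcyclohex-3-en-1-ol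
Conditions: (−)-Ipc2BOMe, allylMgBr, Et2O, 0 °C; then 20, −78 °C to rt; NaOH, H2O2
Reagents that add atoms: allylmagnesium bromide, C=CC[Mg]Br
Why: Brown asymmetric allylboration of the open hydroxy-enal form: the (−)-Ipc2B(allyl) reagent made from (+)-α-pinene adds to the Si face through a chair transition state and should set (S)-C8 under reagent control.

Step 16
Reactants: 21 homoallylic diol
Product: 22 (1R,2S,6S)-6-[(3S)-3-hydroxy-6-methylhepta-1,5-dien-2-yl]-2-[(4-methoxybenzyl)oxy]-3-methylcyclohex-3-en-1-ol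
Conditions: 2-methylbut-2-ene (excess), (H2IMes)(PCy3)Cl2Ru=CHPh (second-generation Grubbs catalyst, 5 mol%), CH2Cl2, 40 °C
Reagents that add atoms: 2-methylbut-2-ene, CC=C(C)C
Why: Olefin cross-metathesis of the monosubstituted alkene with excess 2-methylbut-2-ene should give the prenyl-type C10=C11 alkene, the 1,1-disubstituted and ring alkenes being too hindered to react.

Step 17
Reactants: 22 triene diol, 23 angelic acid (two equivalents react)
Product: 25 bis-angelate (C2 and C8 esters) of 22, via angelic 2,4,6-trichlorobenzoic anhydride 24 (not isolated)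
Conditions: 23 (3 equiv), 2,4,6-trichlorobenzoyl chloride (3 equiv), Et3N, PhMe, rt; then 22, DMAP, 60 °C
Reagents that add atoms: angelic acid (the second equivalent of 23, which forms the second ester), C/C=C(/C)C(=O)O
Why: Yamaguchi esterification: an excess of the mixed anhydride should acylate both secondary alcohols in one operation, each hydroxyl taking up one angeloyl group, and this activation mode is chosen because it should keep the (Z)-geometry of the angelate.

Step 18
Reactants: 25 bis-angelate PMB ether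
Product: 26 bis-angelate with free C3–OH
Conditions: DDQ, CH2Cl2/pH 7 buffer, 0 °C
Reagents that add atoms: none
Why: Oxidative cleavage of the PMB ether by DDQ under neutral conditions frees C3–OH without acyl migration from the cis C2 ester.

Step 19
Reactants: 26 allylic alcohol
Product: 27 4,5-epoxide of 26 (oxirane cis to C3–OH)
Conditions: VO(acac)2 (5 mol%), t-BuOOH, CH2Cl2, 0 °C to rt
Reagents that add atoms: tert-butyl hydroperoxide, CC(C)(C)OO
Why: Hydroxyl-directed vanadium-catalysed epoxidation of the cyclic allylic alcohol delivers oxygen syn to C3–OH, which sets C4 and C5 in the all-cis array and leaves the alkenes that have no directing hydroxyl untouched.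

Step 20
Reactants: 27 monoepoxide
Product: 28 CNP0235377.1 (target)
Conditions: D-fructose-derived Shi ketone (30 mol%), KHSO5 (as 2KHSO5·KHSO4·K2SO4), K2CO3, Bu4NHSO4, MeCN/CH2(OMe)2/aq. Na2B4O7 buffer (pH 10.5), 0 °C
Reagents that add atoms: potassium peroxymonosulfate, [K+].[O-]S(=O)(=O)OO
Why: Shi asymmetric epoxidation: the chiral dioxirane attacks the electron-rich trisubstituted C10=C11 through the spiro transition state and should give the (10R)-oxirane, while the electron-poor C7=C14 and angelate alkenes react far more slowly.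

**Compound list**

1 | but-2-yn-1-ol | CC#CCO | starting material
2 | sodium cyclic alkenyl(alkoxy)bis(2-methoxyethoxy)alanate from 1 (Al on the methyl-bearing carbon, cis to CH2O) | CC1=CCO[Al-]1(OCCOC)OCCOC.[Na+] | intermediate
3 | (Z)-3-iodobut-2-en-1-ol | C/C(I)=C/CO | intermediate
4 | tert-butyl{[(2Z)-3-iodobut-2-en-1-yl]oxy}diphenylsilane | C/C(I)=C/CO[Si](c1ccccc1)(c1ccccc1)C(C)(C)C | intermediate
5 | (R)-2,2-dimethyl-1,3-dioxolane-4-carbaldehyde ((R)-glyceraldehyde acetonide) | CC1(C)OC[C@@H](O1)C=O | starting material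
6 | (E)-4-[(tert-butyldiphenylsilyl)oxy]but-2-en-2-yllithium | C/C([Li])=C/CO[Si](c1ccccc1)(c1ccccc1)C(C)(C)C | intermediate
7 | (1S,2Z)-4-[(tert-butyldiphenylsilyl)oxy]-1-[(4R)-2,2-dimethyl-1,3-dioxolan-4-yl]-2-methylbut-2-en-1-ol (anti) | CC1(C)OC[C@@H](O1)[C@@H](O)/C(C)=C\CO[Si](c2ccccc2)(c2ccccc2)C(C)(C)C | intermediate
8 | PMB ether of 7 | CC1(C)OC[C@@H](O1)[C@@H](OCc2ccc(OC)cc2)/C(C)=C\CO[Si](c3ccccc3)(c3ccccc3)C(C)(C)C | intermediate
9 | (2R,3S,4Z)-6-[(tert-butyldiphenylsilyl)oxy]-3-[(4-methoxybenzyl)oxy]-4-methylhex-4-ene-1,2-diol | OC[C@@H](O)[C@@H](OCc1ccc(OC)cc1)/C(C)=C\CO[Si](c2ccccc2)(c2ccccc2)C(C)(C)C | intermediate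
10 | primary mono-4-methylbenzenesulfonate of 9 | Cc1ccc(cc1)S(=O)(=O)OC[C@@H](O)[C@@H](OCc2ccc(OC)cc2)/C(C)=C\CO[Si](c3ccccc3)(c3ccccc3)C(C)(C)C | intermediate
11 | (2R)-2-{(1S,2Z)-4-[(tert-butyldiphenylsilyl)oxy]-1-[(4-methoxybenzyl)oxy]-2-methylbut-2-en-1-yl}oxirane | C1O[C@H]1[C@@H](OCc2ccc(OC)cc2)/C(C)=C\CO[Si](c3ccccc3)(c3ccccc3)C(C)(C)C | intermediate
12 | (3R,4S,5Z)-7-[(tert-butyldiphenylsilyl)oxy]-4-[(4-methoxybenzyl)oxy]-5-methylhepta-1,5-dien-3-ol | C=C[C@@H](O)[C@@H](OCc1ccc(OC)cc1)/C(C)=C\CO[Si](c2ccccc2)(c2ccccc2)C(C)(C)C | intermediate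
13 | 2-(bromomethyl)acrylic acid | C=C(CBr)C(=O)O | starting material
14 | 2-[(phenylsulfanyl)methyl]acrylic acid | C=C(CSc1ccccc1)C(=O)O | intermediate
15 | 2-[(phenylsulfanyl)methyl]acrylate of 12 | C=C[C@@H](OC(=O)C(=C)CSc1ccccc1)[C@@H](OCc2ccc(OC)cc2)/C(C)=C\CO[Si](c3ccccc3)(c3ccccc3)C(C)(C)C | intermediate
16 | (5R)-5-{(1S,2Z)-4-[(tert-butyldiphenylsilyl)oxy]-1-[(4-methoxybenzyl)oxy]-2-methylbut-2-en-1-yl}-3-[(phenylsulfanyl)methyl]furan-2(5H)-one | O=C1O[C@H](C=C1CSc2ccccc2)[C@@H](OCc3ccc(OC)cc3)/C(C)=C\CO[Si](c4ccccc4)(c4ccccc4)C(C)(C)C | intermediate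
17 | (5R)-5-{(1S,2Z)-4-hydroxy-1-[(4-methoxybenzyl)oxy]-2-methylbut-2-en-1-yl}-3-[(phenylsulfanyl)methyl]furan-2(5H)-one | O=C1O[C@H](C=C1CSc2ccccc2)[C@@H](OCc3ccc(OC)cc3)/C(C)=C\CO | intermediate
18 | (5R)-5-{(1S,2Z)-4-bromo-1-[(4-methoxybenzyl)oxy]-2-methylbut-2-en-1-yl}-3-[(phenylsulfanyl)methyl]furan-2(5H)-one | O=C1O[C@H](C=C1CSc2ccccc2)[C@@H](OCc3ccc(OC)cc3)/C(C)=C\CBr | intermediate
19 | (3aS,7S,7aR)-7-[(4-methoxybenzyl)oxy]-6-methyl-3-methylidene-3a,4,7,7a-tetrahydro-1-benzofuran-2(3H)-one (cis-fused) | C=C1C(=O)O[C@H]2[C@@H](OCc3ccc(OC)cc3)C(C)=CC[C@@H]12 | intermediate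
20 | lactol of 19 (2-hydroxy, anomer mixture) | C=C1C(O)O[C@H]2[C@@H](OCc3ccc(OC)cc3)C(C)=CC[C@@H]12 | intermediate
21 | (1R,2S,6S)-6-[(3S)-3-hydroxyhexa-1,5-dien-2-yl]-2-[(4-methoxybenzyl)oxy]-3-methylcyclohex-3-en-1-ol | C=C([C@H](CC=C)O)[C@@H]1CC=C(C)[C@H](OCc2ccc(OC)cc2)[C@@H]1O | intermediate
22 | (1R,2S,6S)-6-[(3S)-3-hydroxy-6-methylhepta-1,5-dien-2-yl]-2-[(4-methoxybenzyl)oxy]-3-methylcyclohex-3-en-1-ol | C=C([C@H](CC=C(C)C)O)[C@@H]1CC=C(C)[C@H](OCc2ccc(OC)cc2)[C@@H]1O | intermediate
23 | angelic acid ((Z)-2-methylbut-2-enoic acid) | C/C=C(/C)C(=O)O | starting material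
24 | angelic 2,4,6-trichlorobenzoic anhydride | C/C=C(/C)C(=O)OC(=O)c1c(Cl)cc(Cl)cc1Cl | intermediate
25 | bis-angelate (C2–O and C8–O) of 22, C3–OPMB | C=C([C@H](CC=C(C)C)OC(=O)/C(C)=C\C)[C@@H]1CC=C(C)[C@H](OCc2ccc(OC)cc2)[C@@H]1OC(=O)/C(C)=C\C | intermediate
26 | bis-angelate with free C3–OH | C=C([C@H](CC=C(C)C)OC(=O)/C(C)=C\C)[C@@H]1CC=C(C)[C@H](O)[C@@H]1OC(=O)/C(C)=C\C | intermediate
27 | 4,5-epoxide of 26 (oxirane cis to C3–OH, C2–OAng and the C1 side chain) | C=C([C@H](CC=C(C)C)OC(=O)/C(C)=C\C)[C@@H]1C[C@@H]2O[C@]2(C)[C@H](O)[C@@H]1OC(=O)/C(C)=C\C | intermediate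
28 | CNP0235377.1 | C=C([C@H](C[C@H]1OC1(C)C)OC(=O)/C(C)=C\C)[C@@H]1C[C@@H]2O[C@]2(C)[C@H](O)[C@@H]1OC(=O)/C(C)=C\C | target

**Step count and risks**

Total step count: 20. Longest linear sequence: 19 steps (steps 1–7 and 9–20; step 8 is a one-step side branch).

The three steps most likely to fail:

Step 13 (key step). The stabilised allylic radical may add too slowly to the butenolide. Radical dimerisation, E/Z scrambling of the allylic radical, or addition of tin radicals to the butenolide could then compete with ring closure. The fallback changes the ring closure from a radical chain to a two-electron, nickel-mediated coupling of a bis(allylic) dibromide, the known cyclisation of 1,8-dibromo-2,6-dienes with zerovalent nickel to 4-vinylcyclohexenes. It sets out from allylic alcohol 12. Esterification with 2-(bromomethyl)acrylic acid 13 (DCC, CH2Cl2, 0 °C) should give the 2-(bromomethyl)acrylate ester F1. Ring-closing metathesis as in step 10 should give the α-(bromomethyl)butenolide F2, and HF·pyridine the primary allylic alcohol F3. CBr4/PPh3 should then give the dibromide F4. Slow addition of F4 to Ni(cod)2 in DMF at high dilution should join the CH2 terminus of the simple allyl unit (C6) to the substituted terminus of the 2-acylallyl unit (C1), the only pairing that gives an unstrained ring. The fallback comes back to the route at lactone 19.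

Step 3. Facial selectivity in the addition to the α-alkoxy aldehyde may be poor, giving much of the syn (C3-epimeric) alcohol. The fallback sets out from crude 7 (both C3 epimers). Oxidation with Dess–Martin periodinane should give the (Z)-enone F5. Chelation-controlled reduction with Zn(BH4)2 (Et2O, −30 °C) should then deliver hydride to the chelated α-alkoxy ketone and give the anti alcohol, so the fallback comes back to the route at 7.

Step 17. Isomerisation of the angelate to the tiglate under acylation conditions, or incomplete acylation of the hindered C2–OH, may occur. The fallback builds the (Z)-enoates on the substrate and sets out from diol 22. Acylation of both hydroxyls with 2-[bis(2,2,2-trifluoroethoxy)phosphoryl]propanoic acid (excess, DCC, DMAP) should give the bis(phosphonopropionate) F6. Still–Gennari olefination (KN(SiMe3)2, 18-crown-6, THF, −78 °C; then excess acetaldehyde) should convert both phosphonates into (Z)-2-methylbut-2-enoates, and the fallback comes back to the route at 25.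

Further compounds
F1 | step 13 | 2-(bromomethyl)acrylate ester of 12 | C=C[C@@H](OC(=O)C(=C)CBr)[C@@H](OCc1ccc(OC)cc1)/C(C)=C\CO[Si](c2ccccc2)(c2ccccc2)C(C)(C)C
F2 | step 13 | (5R)-3-(bromomethyl)-5-{(1S,2Z)-4-[(tert-butyldiphenylsilyl)oxy]-1-[(4-methoxybenzyl)oxy]-2-methylbut-2-en-1-yl}furan-2(5H)-one | O=C1O[C@H](C=C1CBr)[C@@H](OCc2ccc(OC)cc2)/C(C)=C\CO[Si](c3ccccc3)(c3ccccc3)C(C)(C)C
F3 | step 13 | (5R)-3-(bromomethyl)-5-{(1S,2Z)-4-hydroxy-1-[(4-methoxybenzyl)oxy]-2-methylbut-2-en-1-yl}furan-2(5H)-one | O=C1O[C@H](C=C1CBr)[C@@H](OCc2ccc(OC)cc2)/C(C)=C\CO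
F4 | step 13 | (5R)-5-{(1S,2Z)-4-bromo-1-[(4-methoxybenzyl)oxy]-2-methylbut-2-en-1-yl}-3-(bromomethyl)furan-2(5H)-one | O=C1O[C@H](C=C1CBr)[C@@H](OCc2ccc(OC)cc2)/C(C)=C\CBr
F5 | step 3 | (2Z)-4-[(tert-butyldiphenylsilyl)oxy]-1-[(4R)-2,2-dimethyl-1,3-dioxolan-4-yl]-2-methylbut-2-en-1-one | CC1(C)OC[C@@H](O1)C(=O)/C(C)=C\CO[Si](c2ccccc2)(c2ccccc2)C(C)(C)C
F6 | step 17 | bis{2-[bis(2,2,2-trifluoroethoxy)phosphoryl]propanoate} of 22 | C=C([C@H](CC=C(C)C)OC(=O)C(C)P(=O)(OCC(F)(F)F)OCC(F)(F)F)[C@@H]1CC=C(C)[C@H](OCc2ccc(OC)cc2)[C@@H]1OC(=O)C(C)P(=O)(OCC(F)(F)F)OCC(F)(F)F
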